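## Retrosynthetic overview

1. Target 29 ⇐ dimethyl ether dialdehyde 28 ⇐ tetracycle 25: the two formyl groups and the free phenols come last and by non-acidic means (Br/Li exchange then DMF; thiolate O-demethylation), because the C8 methylidene beside the cyclobutane should not survive TiCl4- or BCl3-type reagents.
2. 25 ⇐ enol triflate 23: the nine-membered ring is closed at C7–C8 by intramolecular B-alkyl Suzuki coupling of a C6=C7 vinyl group with the C8 enol triflate; 23 ⇐ cyclobutane methyl ester 17.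
3. 17 ⇐ diazo ketone 14 (key): the plan rests on the cyclobutane C1–C9–C10–C11, which carries C8 on C9 and the C2 chain on C1 beside the gem-dimethyl carbon C11; it maps onto a 3-alkyl-2-diazo-4,4-dimethylcyclopentanone whose carbonyl carbon is pushed out of the ring as C8 by Wolff contraction.
4. 14 ⇐ vinylchroman 9 + enone 10 (C1–C2 bond and C1 by hydrozirconation and copper-catalysed asymmetric conjugate addition); 9 ⇐ coumarin 1 + boronic acid 2 (Rh phenylation sets C1′, trans alkylation sets C5 with a 2-chloroethyl group as latent vinyl, methylenation/ketalisation, alkynylation of the C4 oxocarbenium ion).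
5. Ring order: chroman (from the coumarin) → cyclopentanone (appended) → cyclobutane (step 9) → nine-membered ring (step 15).

Key step: step 9

Assumption: the text uses caryophyllane labels for the terpenoid carbons (chroman C2 = C4, chroman C3 = C5, chroman C4 = C1′) while systematic names use chroman locants, and 2-chloroethyl triflate is taken as a purchasable reagent (otherwise one operation from 2-chloroethanol and Tf2O).

## Route

Step 1
Reactants: 1 5,7-dimethoxycoumarin; 2 phenylboronic acid
Product: 3 (4S)-5,7-dimethoxy-4-phenylchroman-2-one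
Conditions: Rh(acac)(C2H4)2 (3 mol %), (S)-SEGPHOS (3.3 mol %), 2 in excess, 1,4-dioxane–H2O (10:1), 60 °C
Reagents that add atoms: none
Why: Hayashi–Miyaura rhodium-catalysed asymmetric 1,4-addition, in which the phenylrhodium species held by the chiral bisphosphine adds to one enantiotopic face of the coumarin C3=C4 bond and water protonates the rhodium enolate, so that the ligand sets C1′ (the S-ligand is chosen for the 4S lactone).

Step 2
Reactants: 3 (4S)-5,7-dimethoxy-4-phenylchroman-2-one
Product: 4 (3R,4S)-3-(2-chloroethyl)-5,7-dimethoxy-4-phenylchroman-2-one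
Conditions: LiN(SiMe3)2 (1.0 equiv), THF, −78 °C; ClCH2CH2OTf (1.2 equiv), −78 → −60 °C; AcOH quench at −78 °C
Reagents that add atoms: 2-chloroethyl trifluoromethanesulfonate, ClCCOS(=O)(=O)C(F)(F)F
Why: Lactone enolate alkylation, in which the C1′ phenyl group (pseudoaxial through peri strain with the 5-methoxy group) shields one face so that the triflate is attacked anti to it and C5 is set trans to C1′; the chloride is a spectator that serves as latent C6=C7 vinyl without an oxygen that could trap the later oxocarbenium ion, and the cold quench keeps the product enolate from closing a cyclopropane.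

Step 3
Reactants: 4 (3R,4S)-3-(2-chloroethyl)-5,7-dimethoxy-4-phenylchroman-2-one
Product: 6 (3R,4S)-3-(2-chloroethyl)-2,5,7-trimethoxy-2-methyl-4-phenylchromane (both C2 epimers), via exocyclic enol ether 5 (not isolated)
Conditions: Cp2TiMe2 (2.2 equiv), toluene, 70 °C, dark; filter through basic alumina; then MeOH, PPTS (5 mol %), 0 °C → rt
Reagents that add atoms: dimethyltitanocene, C[Ti](C)(C1C=CC=C1)C1C=CC=C1; methanol, CO
Why: Petasis methylenation turns the lactone carbonyl into the exocyclic enol ether under non-basic conditions that leave C5–H and the C–Cl bond alone, and brief PPTS-catalysed Markovnikov addition of methanol gives the mixed ketal before the cation can equilibrate with the endocyclic enol ether (which would erase C5); the ketal configuration is irrelevant because it is ionised in step 4.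

Step 4
Reactants: 6 (3R,4S)-3-(2-chloroethyl)-2,5,7-trimethoxy-2-methyl-4-phenylchromane
Product: 7 (2R,3R,4S)-3-(2-chloroethyl)-5,7-dimethoxy-2-methyl-4-phenyl-2-[(trimethylsilyl)ethynyl]chromane
Conditions: Me3SiC≡CH, nBuLi, toluene, 0 °C; Me2AlCl, 0 °C → rt; then 6 in CH2Cl2, −20 °C → rt; aqueous potassium sodium tartrate
Reagents that add atoms: (trimethylsilyl)acetylene, C#C[Si](C)(C)C
Why: Organoalane substitution of a ketal, in which the Lewis-acidic alkynylalane ionises both ketal epimers at the methoxy oxygen to one oxocarbenium ion and transfers its sp-carbon ligand in preference to methyl; since peri strain holds the C1′ phenyl group pseudoaxial and its trans neighbour on C5 therefore pseudoaxial too, axial attack anti to the C5 chloroethyl group should place the slim alkynyl group cis to phenyl and the methyl group equatorial (also the more stable C4 epimer), and the aprotic medium prevents proton loss and return from scrambling C5.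

Step 5
Reactants: 7 (2R,3R,4S)-3-(2-chloroethyl)-5,7-dimethoxy-2-methyl-4-phenyl-2-[(trimethylsilyl)ethynyl]chromane
Product: 8 (2R,3R,4S)-3-(2-chloroethyl)-2-ethynyl-5,7-dimethoxy-2-methyl-4-phenylchromane
Conditions: K2CO3, MeOH–THF, rt
Reagents that add atoms: none
Why: Methoxide-mediated protodesilylation of the alkynylsilane, which touches neither the ethers, the primary chloride nor any stereocentre.

Step 6
Reactants: 8 (2R,3R,4S)-3-(2-chloroethyl)-2-ethynyl-5,7-dimethoxy-2-methyl-4-phenylchromane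
Product: 9 (2S,3R,4S)-3-(2-chloroethyl)-2-ethenyl-5,7-dimethoxy-2-methyl-4-phenylchromane
Conditions: H2 (1 atm), Pd/CaCO3 poisoned with Pb(OAc)2, quinoline, EtOAc, rt
Reagents that add atoms: none
Why: Lindlar semi-hydrogenation stops at the alkene on the poisoned palladium surface, and the benzylic bonds and the C–Cl bond are inert under these conditions.

Step 7
Reactants: 9 (2S,3R,4S)-3-(2-chloroethyl)-2-ethenyl-5,7-dimethoxy-2-methyl-4-phenylchromane; 10 4,4-dimethylcyclopent-2-en-1-one
Product: 12 (3S)-3-{2-[(2S,3R,4S)-3-(2-chloroethyl)-5,7-dimethoxy-2-methyl-4-phenylchroman-2-yl]ethyl}-4,4-dimethylcyclopentan-1-one, via alkylzirconocene chloride 11 (not isolated)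
Conditions: Cp2Zr(H)Cl (1.2 equiv), CH2Cl2, rt; then CuCl (10 mol %), AgNTf2 (11 mol %), binaphthol-derived phosphoramidite ligand (10 mol %), 10 (1.5 equiv), Et2O, rt; 1 M HCl work-up
Reagents that add atoms: none
Why: Hydrozirconation places zirconium on the terminal carbon C2 (the internal position is blocked by the quaternary C4), and copper/phosphoramidite-catalysed asymmetric conjugate addition of the alkylzirconocene transfers the chain to the enone β-carbon next to the gem-dimethyl carbon, so that the ligand enantiomer (chosen for 3S) rather than the remote chroman stereocentres sets C1.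

Step 8
Reactants: 12 (3S)-3-{2-[(2S,3R,4S)-3-(2-chloroethyl)-5,7-dimethoxy-2-methyl-4-phenylchroman-2-yl]ethyl}-4,4-dimethylcyclopentan-1-one
Product: 14 (3R)-3-{2-[(2S,3R,4S)-3-(2-chloroethyl)-5,7-dimethoxy-2-methyl-4-phenylchroman-2-yl]ethyl}-2-diazo-4,4-dimethylcyclopentan-1-one, via trifluoroacetyl ketone 13 (not isolated)
Conditions: LiN(SiMe3)2 (1.1 equiv), THF, −78 °C; CF3CO2CH2CF3 (1.2 equiv), −78 °C; 1 M HCl; then MsN3 (1.5 equiv), Et3N (1.5 equiv), H2O (1 equiv), MeCN, rt
Reagents that add atoms: methanesulfonyl azide, CS(=O)(=O)N=[N+]=[N-]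
Why: Detrifluoroacetylative diazo transfer (Regitz type), in which kinetic deprotonation should take the C9 methylene hydrogen anti to the side chain rather than a C10 hydrogen flanked by the gem-dimethyl group, Claisen acylation activates that carbon, and the sulfonyl azide delivers N2 with loss of the trifluoroacetyl group; C1 is untouched (its descriptor changes only through CIP priorities).

Step 9
Reactants: 14 (3R)-3-{2-[(2S,3R,4S)-3-(2-chloroethyl)-5,7-dimethoxy-2-methyl-4-phenylchroman-2-yl]ethyl}-2-diazo-4,4-dimethylcyclopentan-1-one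
Product: 17 methyl (1R,2S)-2-{2-[(2S,3R,4S)-3-(2-chloroethyl)-5,7-dimethoxy-2-methyl-4-phenylchroman-2-yl]ethyl}-3,3-dimethylcyclobutane-1-carboxylate, via cyclobutylidene ketene 15 (not isolated), via cis ester 16 (not isolated)
Conditions: hν (365 nm), degassed MeOH–THF (4:1), 0 °C; then NaOMe (0.3 equiv), MeOH, rt
Reagents that add atoms: methanol, CO
Why: Photoexcitation of the ring-locked s-Z α-diazo ketone expels N2 while the C10 methylene shifts from the carbonyl carbon C8 to C9 (in concert or through the singlet α-keto carbene), giving ketene 15, to which methanol adds. This is the photochemical Wolff ring contraction long used to turn 2-diazocyclopentanones into cyclobutanecarboxylates. The cyclobutane C1–C9–C10–C11 is closed by a 1,2-alkyl shift with five-to-four ring contraction and not by a cyclisation, so C1 is a spectator and keeps its configuration while the expelled carbon becomes the ester carbon C8. C9 arises on protonation as a cis/trans mixture and is then set under thermodynamic control by NaOMe equilibration to the trans-1,2-disubstituted ester, the C1 chain disfavouring the cis isomer. The step needs migration to outrun 1,2-hydride shift from C1–H, C–H insertion and O–H insertion into methanol; the locked s-Z geometry favouring the concerted excited-state path, long-wavelength light that the dimethoxychroman does not absorb, and low temperature should secure this. The regiochemistry was fixed in step 8, since only the C9 diazo isomer gives the ester and the side chain on adjacent carbons beside C11.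

Step 10
Reactants: 17 methyl (1R,2S)-2-{2-[(2S,3R,4S)-3-(2-chloroethyl)-5,7-dimethoxy-2-methyl-4-phenylchroman-2-yl]ethyl}-3,3-dimethylcyclobutane-1-carboxylate
Product: 18 methyl (1R,2S)-2-(2-{(2S,3R,4S)-5,7-dimethoxy-2-methyl-3-[2-(2-nitrophenylselanyl)ethyl]-4-phenylchroman-2-yl}ethyl)-3,3-dimethylcyclobutane-1-carboxylate
Conditions: (2-O2NC6H4Se)2 (0.6 equiv), NaBH4, EtOH–DMF, 0 °C → rt; then 17, NaI (0.2 equiv), 50 °C
Reagents that add atoms: bis(2-nitrophenyl) diselenide, [O-][N+](=O)c1ccccc1[Se][Se]c1ccccc1[N+](=O)[O-]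
Why: SN2 displacement of the primary chloride (through the iodide formed in situ, Finkelstein) by the soft arylselenolate, a weakly basic nucleophile that should leave the ester, the aryl ethers and the trans C9 centre alone.

Step 11
Reactants: 18 methyl (1R,2S)-2-(2-{(2S,3R,4S)-5,7-dimethoxy-2-methyl-3-[2-(2-nitrophenylselanyl)ethyl]-4-phenylchroman-2-yl}ethyl)-3,3-dimethylcyclobutane-1-carboxylate
Product: 20 methyl (1R,2S)-2-{2-[(2S,3R,4S)-3-ethenyl-5,7-dimethoxy-2-methyl-4-phenylchroman-2-yl]ethyl}-3,3-dimethylcyclobutane-1-carboxylate, via selenoxide 19 (not isolated)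
Conditions: 30% aq. H2O2, pyridine, THF, 0 °C → rt
Reagents that add atoms: none
Why: Grieco-type selenoxide syn-elimination, in which oxidation at selenium is followed at room temperature by intramolecular removal of a C6 hydrogen (the only β-hydrogens), unveiling the C6=C7 vinyl group on C5.

Step 12
Reactants: 20 methyl (1R,2S)-2-{2-[(2S,3R,4S)-3-ethenyl-5,7-dimethoxy-2-methyl-4-phenylchroman-2-yl]ethyl}-3,3-dimethylcyclobutane-1-carboxylate
Product: 21 (1R,2S)-2-{2-[(2S,3R,4S)-3-ethenyl-5,7-dimethoxy-2-methyl-4-phenylchroman-2-yl]ethyl}-N-methoxy-N,3,3-trimethylcyclobutane-1-carboxamide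
Conditions: MeNH(OMe)·HCl (3 equiv), iPrMgCl (6 equiv), THF, −20 → 0 °C
Reagents that add atoms: N,O-dimethylhydroxylamine hydrochloride, CNOC.Cl
Why: Weinreb amide formation by aminolysis of the ester with the chloromagnesium amide, which works on hindered esters; C9 is already the thermodynamically preferred trans epimer, so the basic medium cannot erode it.

Step 13
Reactants: 21 (1R,2S)-2-{2-[(2S,3R,4S)-3-ethenyl-5,7-dimethoxy-2-methyl-4-phenylchroman-2-yl]ethyl}-N-methoxy-N,3,3-trimethylcyclobutane-1-carboxamide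
Product: 22 1-[(1R,2S)-2-{2-[(2S,3R,4S)-3-ethenyl-5,7-dimethoxy-2-methyl-4-phenylchroman-2-yl]ethyl}-3,3-dimethylcyclobutyl]ethan-1-one
Conditions: MeMgBr (3 equiv), THF, 0 °C; aq. NH4Cl
Reagents that add atoms: methylmagnesium bromide, C[Mg]Br
Why: Weinreb ketone synthesis, in which the Grignard adduct is held as the chelated tetrahedral intermediate and releases the methyl ketone only on work-up, so no second addition occurs.

Step 14
Reactants: 22 1-[(1R,2S)-2-{2-[(2S,3R,4S)-3-ethenyl-5,7-dimethoxy-2-methyl-4-phenylchroman-2-yl]ethyl}-3,3-dimethylcyclobutyl]ethan-1-one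
Product: 23 1-[(1R,2S)-2-{2-[(2S,3R,4S)-3-ethenyl-5,7-dimethoxy-2-methyl-4-phenylchroman-2-yl]ethyl}-3,3-dimethylcyclobutyl]ethenyl trifluoromethanesulfonate
Conditions: KN(SiMe3)2 (1.05 equiv), THF, −78 °C; PhNTf2 (1.1 equiv), −78 → −30 °C
Reagents that add atoms: N-phenylbis(trifluoromethanesulfonimide), O=S(=O)(N(c1ccccc1)S(=O)(=O)C(F)(F)F)C(F)(F)F
Why: Kinetic enolisation at the methyl group (deprotonation at C9 would give a strained cyclobutylidene enolate) and O-triflation give the terminal enol triflate that carries C8 and the future methylidene carbon; the base is kept near one equivalent to avoid elimination to the alkyne.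

Step 15
Reactants: 23 1-[(1R,2S)-2-{2-[(2S,3R,4S)-3-ethenyl-5,7-dimethoxy-2-methyl-4-phenylchroman-2-yl]ethyl}-3,3-dimethylcyclobutyl]ethenyl trifluoromethanesulfonate
Product: 25 (1S,4S,5R,9R,1′S)-tetracyclic dimethyl ether (the target skeleton with OMe at chroman C5 and C7 and H at chroman C6 and C8), via alkylborane 24 (not isolated)
Conditions: 9-BBN dimer (1.5 equiv B–H), THF, 0 °C → rt; then slow addition to Pd(dppf)Cl2 (20 mol %), AsPh3 (20 mol %), Cs2CO3 (3 equiv), DMF–THF–H2O, 50 °C, final concentration 2 mM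
Reagents that add atoms: none
Why: Intramolecular B-alkyl Suzuki–Miyaura coupling, in which 9-BBN hydroborates only the monosubstituted vinyl group (boron on C7; the electron-poor enol triflate alkene is left), zerovalent palladium inserts into the C8–OTf bond, the base-activated borane transmetallates and reductive elimination forms C7–C8, closing the nine-membered ring under high dilution with the methylidene already in place and without creating a stereocentre.

Step 16
Reactants: 25 (1S,4S,5R,9R,1′S)-tetracyclic dimethyl ether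
Product: 26 (1S,4S,5R,9R,1′S)-tetracyclic dimethyl ether brominated at chroman C6 and C8
Conditions: NBS (2.05 equiv), MeCN, −20 → 0 °C, dark
Reagents that add atoms: N-bromosuccinimide, O=C1CCC(=O)N1Br
Why: Electrophilic aromatic bromination, for which the two free positions of the trioxygenated ring are far more nucleophilic than the 1,1-disubstituted alkene toward NBS in a polar, nucleophile-free medium without light.

Step 17
Reactants: 26 (1S,4S,5R,9R,1′S)-tetracyclic dimethyl ether brominated at chroman C6 and C8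
Product: 28 (1S,4S,5R,9R,1′S)-tetracyclic dimethyl ether formylated at chroman C6 and C8, via dilithio arene 27 (not isolated)
Conditions: tBuLi (4.4 equiv), THF, −78 °C; DMF (6 equiv), −78 → 0 °C; aq. NH4Cl
Reagents that add atoms: N,N-dimethylformamide, CN(C)C=O
Why: Double bromine–lithium exchange followed by Bouveault formylation, each aryllithium being flanked and stabilised by two alkoxy groups; the non-acidic conditions avoid the TiCl4-mediated Rieche formylation, whose electrophile and Lewis acid would attack the methylidene group once the ring is deactivated by the first formyl group.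

Step 18
Reactants: 28 (1S,4S,5R,9R,1′S)-tetracyclic dimethyl ether formylated at chroman C6 and C8
Product: 29 CNP0253700.1, (1S,4S,5R,9R,1′S)
Conditions: NaSEt (8 equiv), DMF, 100 °C; then cold 1 M HCl
Reagents that add atoms: none
Why: Nucleophilic O-demethylation (SN2 attack of thiolate on the methyl carbons), made easy because both methoxy groups are ortho/para to formyl groups so that the phenoxides are good leaving groups, while the basic, Lewis-acid-free medium spares the tertiary chroman ether and the exocyclic alkene that boron halides would ionise or protonate.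

## Compound list

1 | 5,7-dimethoxycoumarin | COc1cc(OC)c2ccc(=O)oc2c1 | starting material
2 | phenylboronic acid | OB(O)c1ccccc1 | starting material
3 | (4S)-5,7-dimethoxy-4-phenylchroman-2-one | O=C1C[C@@H](c2ccccc2)c2c(OC)cc(OC)cc2O1 | intermediate
4 | (3R,4S)-3-(2-chloroethyl)-5,7-dimethoxy-4-phenylchroman-2-one (3,4-trans) | ClCC[C@@H]1[C@@H](c2ccccc2)c2c(OC)cc(OC)cc2OC1=O | intermediate
5 | (3R,4S)-3-(2-chloroethyl)-5,7-dimethoxy-2-methylidene-4-phenylchromane | ClCC[C@@H]1[C@@H](c2ccccc2)c2c(OC)cc(OC)cc2OC1=C | intermediate (not isolated)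
6 | (3R,4S)-3-(2-chloroethyl)-2,5,7-trimethoxy-2-methyl-4-phenylchromane, both C2 epimers | ClCC[C@@H]1[C@@H](c2ccccc2)c2c(OC)cc(OC)cc2OC1(C)OC | intermediate
7 | (2R,3R,4S)-3-(2-chloroethyl)-5,7-dimethoxy-2-methyl-4-phenyl-2-[(trimethylsilyl)ethynyl]chromane | ClCC[C@@H]1[C@@H](c2ccccc2)c2c(OC)cc(OC)cc2O[C@@]1(C)C#C[Si](C)(C)C | intermediate
8 | (2R,3R,4S)-3-(2-chloroethyl)-2-ethynyl-5,7-dimethoxy-2-methyl-4-phenylchromane | ClCC[C@@H]1[C@@H](c2ccccc2)c2c(OC)cc(OC)cc2O[C@@]1(C)C#C | intermediate
9 | (2S,3R,4S)-3-(2-chloroethyl)-2-ethenyl-5,7-dimethoxy-2-methyl-4-phenylchromane | ClCC[C@@H]1[C@@H](c2ccccc2)c2c(OC)cc(OC)cc2O[C@@]1(C)C=C | intermediate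
10 | 4,4-dimethylcyclopent-2-en-1-one | CC1(C)CC(=O)C=C1 | starting material
11 | chloro{2-[(2S,3R,4S)-3-(2-chloroethyl)-5,7-dimethoxy-2-methyl-4-phenylchroman-2-yl]ethyl}bis(cyclopentadienyl)zirconium | ClCC[C@@H]1[C@@H](c2ccccc2)c2c(OC)cc(OC)cc2O[C@@]1(C)CC[Zr](Cl)(C1C=CC=C1)C1C=CC=C1 | intermediate (not isolated)
12 | (3S)-3-{2-[(2S,3R,4S)-3-(2-chloroethyl)-5,7-dimethoxy-2-methyl-4-phenylchroman-2-yl]ethyl}-4,4-dimethylcyclopentan-1-one | ClCC[C@@H]1[C@@H](c2ccccc2)c2c(OC)cc(OC)cc2O[C@@]1(C)CC[C@H]1CC(=O)CC1(C)C | intermediate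
13 | (3S)-3-{2-[(2S,3R,4S)-3-(2-chloroethyl)-5,7-dimethoxy-2-methyl-4-phenylchroman-2-yl]ethyl}-4,4-dimethyl-2-(trifluoroacetyl)cyclopentan-1-one (C2 epimers, largely enolised) | ClCC[C@@H]1[C@@H](c2ccccc2)c2c(OC)cc(OC)cc2O[C@@]1(C)CC[C@H]1C(C(=O)C(F)(F)F)C(=O)CC1(C)C | intermediate (not isolated)
14 | (3R)-3-{2-[(2S,3R,4S)-3-(2-chloroethyl)-5,7-dimethoxy-2-methyl-4-phenylchroman-2-yl]ethyl}-2-diazo-4,4-dimethylcyclopentan-1-one | ClCC[C@@H]1[C@@H](c2ccccc2)c2c(OC)cc(OC)cc2O[C@@]1(C)CC[C@H]1C(=[N+]=[N-])C(=O)CC1(C)C | intermediate (key-step precursor)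
15 | 2-[(2R)-2-{2-[(2S,3R,4S)-3-(2-chloroethyl)-5,7-dimethoxy-2-methyl-4-phenylchroman-2-yl]ethyl}-3,3-dimethylcyclobutylidene]ethen-1-one | ClCC[C@@H]1[C@@H](c2ccccc2)c2c(OC)cc(OC)cc2O[C@@]1(C)CC[C@H]1C(=C=O)CC1(C)C | intermediate (not isolated)
16 | methyl (1S,2S)-2-{2-[(2S,3R,4S)-3-(2-chloroethyl)-5,7-dimethoxy-2-methyl-4-phenylchroman-2-yl]ethyl}-3,3-dimethylcyclobutane-1-carboxylate (cis) | ClCC[C@@H]1[C@@H](c2ccccc2)c2c(OC)cc(OC)cc2O[C@@]1(C)CC[C@H]1[C@@H](C(=O)OC)CC1(C)C | intermediate (not isolated)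
17 | methyl (1R,2S)-2-{2-[(2S,3R,4S)-3-(2-chloroethyl)-5,7-dimethoxy-2-methyl-4-phenylchroman-2-yl]ethyl}-3,3-dimethylcyclobutane-1-carboxylate (trans) | ClCC[C@@H]1[C@@H](c2ccccc2)c2c(OC)cc(OC)cc2O[C@@]1(C)CC[C@H]1[C@H](C(=O)OC)CC1(C)C | intermediate (key-step product)
18 | methyl (1R,2S)-2-(2-{(2S,3R,4S)-5,7-dimethoxy-2-methyl-3-[2-(2-nitrophenylselanyl)ethyl]-4-phenylchroman-2-yl}ethyl)-3,3-dimethylcyclobutane-1-carboxylate | [O-][N+](=O)c1ccccc1[Se]CC[C@@H]1[C@@H](c2ccccc2)c2c(OC)cc(OC)cc2O[C@@]1(C)CC[C@H]1[C@H](C(=O)OC)CC1(C)C | intermediate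
19 | selenoxide of 18 (Se=O; configuration at selenium undefined) | [O-][N+](=O)c1ccccc1[Se](=O)CC[C@@H]1[C@@H](c2ccccc2)c2c(OC)cc(OC)cc2O[C@@]1(C)CC[C@H]1[C@H](C(=O)OC)CC1(C)C | intermediate (not isolated)
20 | methyl (1R,2S)-2-{2-[(2S,3R,4S)-3-ethenyl-5,7-dimethoxy-2-methyl-4-phenylchroman-2-yl]ethyl}-3,3-dimethylcyclobutane-1-carboxylate | C=C[C@@H]1[C@@H](c2ccccc2)c2c(OC)cc(OC)cc2O[C@@]1(C)CC[C@H]1[C@H](C(=O)OC)CC1(C)C | intermediate
21 | (1R,2S)-2-{2-[(2S,3R,4S)-3-ethenyl-5,7-dimethoxy-2-methyl-4-phenylchroman-2-yl]ethyl}-N-methoxy-N,3,3-trimethylcyclobutane-1-carboxamide | C=C[C@@H]1[C@@H](c2ccccc2)c2c(OC)cc(OC)cc2O[C@@]1(C)CC[C@H]1[C@H](C(=O)N(C)OC)CC1(C)C | intermediate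
22 | 1-[(1R,2S)-2-{2-[(2S,3R,4S)-3-ethenyl-5,7-dimethoxy-2-methyl-4-phenylchroman-2-yl]ethyl}-3,3-dimethylcyclobutyl]ethan-1-one | C=C[C@@H]1[C@@H](c2ccccc2)c2c(OC)cc(OC)cc2O[C@@]1(C)CC[C@H]1[C@H](C(C)=O)CC1(C)C | intermediate
23 | 1-[(1R,2S)-2-{2-[(2S,3R,4S)-3-ethenyl-5,7-dimethoxy-2-methyl-4-phenylchroman-2-yl]ethyl}-3,3-dimethylcyclobutyl]ethenyl trifluoromethanesulfonate | C=C[C@@H]1[C@@H](c2ccccc2)c2c(OC)cc(OC)cc2O[C@@]1(C)CC[C@H]1[C@H](C(=C)OS(=O)(=O)C(F)(F)F)CC1(C)C | intermediate
24 | 1-[(1R,2S)-2-(2-{(2S,3R,4S)-3-[2-(9-borabicyclo[3.3.1]nonan-9-yl)ethyl]-5,7-dimethoxy-2-methyl-4-phenylchroman-2-yl}ethyl)-3,3-dimethylcyclobutyl]ethenyl trifluoromethanesulfonate | C1CCC2CCCC1B2CC[C@@H]1[C@@H](c2ccccc2)c2c(OC)cc(OC)cc2O[C@@]1(C)CC[C@H]1[C@H](C(=C)OS(=O)(=O)C(F)(F)F)CC1(C)C | intermediate (not isolated)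
25 | (1S,4S,5R,9R,1′S)-tetracyclic dimethyl ether: target skeleton with OMe at chroman C5 and C7 and H at chroman C6 and C8 | C=C1CC[C@@H]2[C@@H](c3ccccc3)c3c(OC)cc(OC)cc3O[C@@]2(C)CC[C@H]2[C@H]1CC2(C)C | intermediate
26 | (1S,4S,5R,9R,1′S)-dibromide: 25 with Br at chroman C6 and C8 | C=C1CC[C@@H]2[C@@H](c3ccccc3)c3c(OC)c(Br)c(OC)c(Br)c3O[C@@]2(C)CC[C@H]2[C@H]1CC2(C)C | intermediate
27 | (1S,4S,5R,9R,1′S)-dilithio arene: 25 with Li at chroman C6 and C8 | C=C1CC[C@@H]2[C@@H](c3ccccc3)c3c(OC)c([Li])c(OC)c([Li])c3O[C@@]2(C)CC[C@H]2[C@H]1CC2(C)C | intermediate (not isolated)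
28 | (1S,4S,5R,9R,1′S)-dialdehyde dimethyl ether: 25 with CHO at chroman C6 and C8 | C=C1CC[C@@H]2[C@@H](c3ccccc3)c3c(OC)c(C=O)c(OC)c(C=O)c3O[C@@]2(C)CC[C@H]2[C@H]1CC2(C)C | intermediate
29 | CNP0253700.1, (1S,4S,5R,9R,1′S): chroman-5,7-diol-6,8-dicarbaldehyde fused to the caryophyllane unit | C=C1CC[C@@H]2[C@@H](c3ccccc3)c3c(O)c(C=O)c(O)c(C=O)c3O[C@@]2(C)CC[C@H]2[C@H]1CC2(C)C | target

## Step count and risk

Total step count: 18 steps. Longest linear sequence: 18 steps, from 1; the enone 10 enters unchanged at step 7.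

Steps most likely to fail:

Step 15. The alkylborane may couple intermolecularly, or the alkylpalladium intermediate may be lost by β-hydride elimination or protodeboronation, faster than the strained nine-membered ring closes. The fallback forms the same C7–C8 bond by a Nozaki–Hiyama–Kishi closure and then removes the extra oxygen. It sets out from 23: the borane 24 is oxidised with NaBO3·4H2O to the primary alcohol F1, and Dess–Martin periodinane gives the aldehyde F2. CrCl2 with catalytic NiCl2 in DMSO–THF at high dilution adds the alkenyl triflate carbon C8 to the C7 aldehyde to give the cyclic allylic alcohol F3. ClCO2Me and pyridine give the methyl carbonate F4. Tsuji reduction (Pd(OAc)2, PBu3, HCO2NH4, dioxane, 100 °C) delivers hydride to the ring terminus C7 of the allyl complex, keeps the 1,1-disubstituted alkene, and comes back to the route at 25.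

Step 7. Carbometalation at the enone β-carbon, shielded by the adjacent gem-dimethyl group, may be slow, so that the alkylzirconium is lost by protonolysis or the facial control erodes. The fallback transfers an alkenyl group with rhodium instead of an alkyl group with copper. It sets out from alkyne 8 (step 6 is then skipped): pinacolborane with catalytic Cp2Zr(H)Cl and Et3N at 60 °C gives the (E)-alkenylboronate F5. Hayashi–Miyaura addition to 10 ([Rh(OH)(cod)]2, the BINAP enantiomer chosen for the required face, KOH, dioxane–H2O, 60 °C) gives the alkenyl ketone F6. Hydrogenation (H2, Pd/C, EtOAc) saturates the only alkene present and comes back to the route at 12.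

Step 4. The alkynyl group may be delivered to the face of the oxocarbenium ion anti to phenyl (giving the C4 epimer), or the cation may lose a proton to the 4H-chromene. The fallback exchanges the roles of the two carbon substituents. It sets out from lactone 4: LiC≡CSiMe3 in THF at −78 °C gives the ynone-phenol F7, and HC(OMe)3, MeOH and camphorsulfonic acid close it to the cyclic alkynyl methyl ketal F8. Me3Al (CH2Cl2, −78 → 0 °C) then methylates the alkynyl-stabilised oxocarbenium ion. With the same facial bias the methyl group now takes the face that the alkynyl group took before, which leaves the alkynyl group cis to phenyl and comes back to the route at 7.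

Further compounds
F1 | step 15 | 1-[(1R,2S)-2-{2-[(2S,3R,4S)-3-(2-hydroxyethyl)-5,7-dimethoxy-2-methyl-4-phenylchroman-2-yl]ethyl}-3,3-dimethylcyclobutyl]ethenyl trifluoromethanesulfonate | OCC[C@@H]1[C@@H](c2ccccc2)c2c(OC)cc(OC)cc2O[C@@]1(C)CC[C@H]1[C@H](C(=C)OS(=O)(=O)C(F)(F)F)CC1(C)C
F2 | step 15 | 1-[(1R,2S)-2-{2-[(2S,3R,4S)-5,7-dimethoxy-2-methyl-3-(2-oxoethyl)-4-phenylchroman-2-yl]ethyl}-3,3-dimethylcyclobutyl]ethenyl trifluoromethanesulfonate | O=CC[C@@H]1[C@@H](c2ccccc2)c2c(OC)cc(OC)cc2O[C@@]1(C)CC[C@H]1[C@H](C(=C)OS(=O)(=O)C(F)(F)F)CC1(C)C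
F3 | step 15 | C7-hydroxy derivative of 25 (allylic alcohol, C7 epimers) | C=C1C(O)C[C@@H]2[C@@H](c3ccccc3)c3c(OC)cc(OC)cc3O[C@@]2(C)CC[C@H]2[C@H]1CC2(C)C
F4 | step 15 | C7 methyl carbonate of F3 (C7 epimers) | C=C1C(OC(=O)OC)C[C@@H]2[C@@H](c3ccccc3)c3c(OC)cc(OC)cc3O[C@@]2(C)CC[C@H]2[C@H]1CC2(C)C
F5 | step 7 | 2-[(E)-2-{(2S,3R,4S)-3-(2-chloroethyl)-5,7-dimethoxy-2-methyl-4-phenylchroman-2-yl}ethenyl]-4,4,5,5-tetramethyl-1,3,2-dioxaborolane | ClCC[C@@H]1[C@@H](c2ccccc2)c2c(OC)cc(OC)cc2O[C@@]1(C)/C=C/B1OC(C)(C)C(C)(C)O1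
F6 | step 7 | (3R)-3-[(E)-2-{(2S,3R,4S)-3-(2-chloroethyl)-5,7-dimethoxy-2-methyl-4-phenylchroman-2-yl}ethenyl]-4,4-dimethylcyclopentan-1-one | ClCC[C@@H]1[C@@H](c2ccccc2)c2c(OC)cc(OC)cc2O[C@@]1(C)/C=C/[C@H]1CC(=O)CC1(C)C
F7 | step 4 | (4R)-6-chloro-4-[(S)-(2-hydroxy-4,6-dimethoxyphenyl)(phenyl)methyl]-1-(trimethylsilyl)hex-1-yn-3-one | ClCC[C@@H](C(=O)C#C[Si](C)(C)C)[C@@H](c1ccccc1)c1c(OC)cc(OC)cc1O
F8 | step 4 | (3R,4S)-3-(2-chloroethyl)-2,5,7-trimethoxy-4-phenyl-2-[(trimethylsilyl)ethynyl]chromane, both C2 epimers | ClCC[C@@H]1[C@@H](c2ccccc2)c2c(OC)cc(OC)cc2OC1(OC)C#C[Si](C)(C)C
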